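**Retrosynthetic overview**

Numbering (thymol type): ring C1 carries C7H2O, ring C3 the phenolic O, ring C4 the oxirane carbon C8; C9 is the oxirane CH2 and C10 the CH2OAc carbon.
1. The oxirane is the only ring made (the benzene ring is bought) and is closed last, by 3-exo-tet O-alkylation in a C8–OH/C9–Br bromohydrin. The three esters come from three chemoselective acylations (C7–O, then C10–O, then the phenolic O).
2. Key disconnection C4–C8: a catalytic enantioselective ortho-Friedel–Crafts hydroxyalkylation of 3-hydroxybenzyl isovalerate with ethyl bromopyruvate. One operation makes the C–C bond and the quaternary stereocenter C8 with its oxygen, and delivers C9 as CH2Br and C10 as an ester.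
3. Enabling feature: the phenolic oxygen on C3 sits next to C4 and can carry the chiral titanium centre that delivers the electrophile to C4 only. C8 is a carbinol carbon flanked by two oxygenated one-carbon arms (C9, C10), i.e. the ketone carbon of a 3-substituted pyruvate.

Key step: step 2

Assumption: for step 2, which antipode of 6,6′-dibromo-BINOL delivers the (2S)-adduct is to be fixed in the first run (the bromine atom allows assignment by anomalous dispersion).

**Route**

Step 1
Reactants: 1 3-hydroxybenzyl alcohol
Product: 2 3-hydroxybenzyl 3-methylbutanoate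
Conditions: isovaleric acid (3 equiv), Novozym 435 (immobilised CAL-B), 4 Å MS, MTBE, 45 °C
Reagents that add atoms: isovaleric acid (3-methylbutanoic acid), CC(C)CC(=O)O
Why: Lipase-catalysed chemoselective esterification, in which the enzyme should acylate the primary benzylic hydroxyl and leave the phenolic hydroxyl free, so that no protecting group is needed.

Step 2
Reactants: 2 3-hydroxybenzyl 3-methylbutanoate; 3 ethyl bromopyruvate (ethyl 3-bromo-2-oxopropanoate)
Product: 4 ethyl (2S)-3-bromo-2-hydroxy-2-(2-hydroxy-4-{[(3-methylbutanoyl)oxy]methyl}phenyl)propanoate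
Conditions: Ti(OiPr)4 (20 mol %), 6,6′-dibromo-BINOL (40 mol %, the antipode that furnishes the (2S)-adduct), 4 Å MS, toluene, 0 °C
Reagents that add atoms: none
Why: The phenol should exchange onto the BINOLate–titanium centre as an aryloxide while ketoester 3 chelates the same metal through its two carbonyl oxygens, so that ring carbon C4 attacks the activated ketone carbon through a closed six-membered transition state (Ti–O–C3=C4···C8=O), after which proton loss restores the arene. The closest known reaction type is the Ti(IV)/BINOL-catalysed ortho-selective Friedel–Crafts hydroxyalkylation of phenols with trifluoropyruvate and glyoxylate esters, the catalytic form of the ortho-specific hydroxyalkylation of metal phenolates with pyruvates. No ring is closed. The new stereocenter C8 is controlled by the C2-symmetric BINOLate, which leaves one face of the chelated ketone open to the bound aryloxide, and the ligand antipode is chosen to give 2S. The step needs attack at C4 rather than at the para position C6 or the flanked ortho position C2, which metal-bound delivery and the C1 substituent next to C2 should secure, and carbonyl addition rather than O-alkylation at CH2Br, which the base-free Lewis-acid medium should secure. The bromomethyl group makes the ketone more electrophilic than that of ethyl pyruvate, which should compensate for the modest nucleophilicity of the phenol.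

Step 3
Reactants: 4 ethyl (2S)-3-bromo-2-hydroxy-2-(2-hydroxy-4-{[(3-methylbutanoyl)oxy]methyl}phenyl)propanoate
Product: 5 {4-[(2S)-1-bromo-2,3-dihydroxypropan-2-yl]-3-hydroxyphenyl}methyl 3-methylbutanoate
Conditions: BH3·SMe2 (3.5 equiv), NaBH4 (5 mol %), THF, 0 °C → rt; then MeOH
Reagents that add atoms: none
Why: Hydroxyl-directed borane reduction of an α-hydroxy ester, in which boron bound at the C8 oxygen should deliver hydride intramolecularly to the neighbouring ester while the remote isovalerate, the C9–Br bond and C8 itself (no bond to it is touched) are left alone.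

Step 4
Reactants: 5 {4-[(2S)-1-bromo-2,3-dihydroxypropan-2-yl]-3-hydroxyphenyl}methyl 3-methylbutanoate
Product: 6 {4-[(2S)-1-acetoxy-3-bromo-2-hydroxypropan-2-yl]-3-hydroxyphenyl}methyl 3-methylbutanoate
Conditions: AcCl (1.1 equiv), 2,4,6-collidine (2 equiv), CH2Cl2, −78 °C
Reagents that add atoms: acetyl chloride, CC(=O)Cl
Why: Selective acetylation of a primary alcohol with acetyl chloride and a hindered pyridine base at low temperature, where the neutral primary C10 hydroxyl should react well ahead of the hindered, hydrogen-bonded phenol and the tertiary C8 hydroxyl; with bromine on C9 and acetate on C10 the two arms cannot exchange roles.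

Step 5
Reactants: 6 {4-[(2S)-1-acetoxy-3-bromo-2-hydroxypropan-2-yl]-3-hydroxyphenyl}methyl 3-methylbutanoate
Product: 7 2-[(2S)-1-acetoxy-3-bromo-2-hydroxypropan-2-yl]-5-{[(3-methylbutanoyl)oxy]methyl}phenyl (2Z)-2-methylbut-2-enoate
Conditions: angelic anhydride (1.5 equiv), Et3N (2 equiv), CH2Cl2, 0 °C → rt
Reagents that add atoms: angelic anhydride [(2Z)-2-methylbut-2-enoic anhydride], C/C=C(/C)C(=O)OC(=O)/C(C)=C\C
Why: Base-mediated acylation of a phenol with an anhydride, in which only the phenol is acidic enough to react (the tertiary alcohol is inert) and the absence of a nucleophilic acyl-transfer catalyst should keep the Z geometry of the angelate.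

Step 6
Reactants: 7 2-[(2S)-1-acetoxy-3-bromo-2-hydroxypropan-2-yl]-5-{[(3-methylbutanoyl)oxy]methyl}phenyl (2Z)-2-methylbut-2-enoate
Product: 8 [(2R)-2-(2-{[(2Z)-2-methylbut-2-enoyl]oxy}-4-{[(3-methylbutanoyl)oxy]methyl}phenyl)oxiran-2-yl]methyl acetate (target)
Conditions: Cs2CO3 (1.5 equiv), dry MeCN, 0 °C
Reagents that add atoms: none
Why: Intramolecular Williamson etherification (bromohydrin to epoxide, 3-exo-tet), in which the C8 oxygen displaces bromide at C9 without touching any bond to C8, so the (S)-bromohydrin should give the (R)-oxirane (the descriptor changes by CIP priority only), ring closure at a fully substituted carbinol being expected to outrun acyl migration.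

**Compound list**

1 | 3-hydroxybenzyl alcohol | OCc1cccc(O)c1 | starting material
2 | 3-hydroxybenzyl 3-methylbutanoate | CC(C)CC(=O)OCc1cccc(O)c1 | intermediate
3 | ethyl bromopyruvate | CCOC(=O)C(=O)CBr | starting material
4 | ethyl (2S)-3-bromo-2-hydroxy-2-(2-hydroxy-4-{[(3-methylbutanoyl)oxy]methyl}phenyl)propanoate | CCOC(=O)[C@](O)(CBr)c1ccc(COC(=O)CC(C)C)cc1O | intermediate
5 | {4-[(2S)-1-bromo-2,3-dihydroxypropan-2-yl]-3-hydroxyphenyl}methyl 3-methylbutanoate | OC[C@](O)(CBr)c1ccc(COC(=O)CC(C)C)cc1O | intermediate
6 | {4-[(2S)-1-acetoxy-3-bromo-2-hydroxypropan-2-yl]-3-hydroxyphenyl}methyl 3-methylbutanoate | CC(=O)OC[C@](O)(CBr)c1ccc(COC(=O)CC(C)C)cc1O | intermediate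
7 | 2-[(2S)-1-acetoxy-3-bromo-2-hydroxypropan-2-yl]-5-{[(3-methylbutanoyl)oxy]methyl}phenyl (2Z)-2-methylbut-2-enoate | CC(=O)OC[C@](O)(CBr)c1ccc(COC(=O)CC(C)C)cc1OC(=O)/C(C)=C\C | intermediate
8 | [(2R)-2-(2-{[(2Z)-2-methylbut-2-enoyl]oxy}-4-{[(3-methylbutanoyl)oxy]methyl}phenyl)oxiran-2-yl]methyl acetate | C/C=C(/C)C(=O)Oc1cc(COC(=O)CC(C)C)ccc1[C@]1(COC(C)=O)CO1 | target

**Step count**

Total steps: 6. Longest linear sequence: 6 steps (1 → 2 → 4 → 5 → 6 → 7 → 8).

**Steps most likely to fail, highest risk first**

Step 2. The process at risk is slow addition of the weakly activated phenol to the ketoester under catalytic turnover (the chelating product holding on to titanium), with erosion of enantiofacial control and competing self-condensation of the enolisable ketoester. The fallback replaces catalyst control by auxiliary control; it sets out from 2 and comes back at 5. Phenol 2 is combined, in the presence of TiCl4 (1 equiv) in CH2Cl2 at −40 °C, with (1R,2S,5R)-8-phenylmenthyl 3-bromopyruvate F1, which is made by DCC esterification of (−)-8-phenylmenthol with bromopyruvic acid. The stoichiometric, metal-bound ortho-hydroxyalkylation should take place on the keto face that the phenyl ring of the auxiliary does not cover and give the 8-phenylmenthyl (2S)-hydroxy ester F2 (the antipodal auxiliary is taken if the other face reacts). The borane reduction of step 3, applied to F2, releases the auxiliary and gives 5.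

Step 6. The process at risk is migration of the angeloyl group from the phenolic oxygen to the C8 alkoxide before ring closure, followed by attack of the liberated phenoxide on C9. The fallback closes the ring before the phenol ester is in place; it sets out from 6 and comes back at 8. The phenol of 6 is silylated (TIPSCl, imidazole, DMF, 0 °C) to give the triisopropylsilyl ether F3. Cs2CO3 in MeCN then closes the oxirane to give the silyl ether epoxide F4, with no acyl group next to the alkoxide. Slow addition of TBAF to a mixture of F4 and angelic anhydride (THF, −40 °C) exchanges silyl for angeloyl in one flask, the phenoxide being acylated as it is set free, to give 8.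

Step 3. The process at risk is incomplete chemoselectivity of the reduction: attack on the isovalerate, or displacement of bromide by an oxygen nucleophile, during a slow reduction of the hindered tertiary hydroxy ester. The fallback activates the ester through a temporary ring; it sets out from 4 and comes back at 5. Compound 4 is lactonised (TsOH cat., toluene, 70 °C) to the benzofuranone [(3S)-3-(bromomethyl)-3-hydroxy-2-oxo-2,3-dihydro-1-benzofuran-6-yl]methyl 3-methylbutanoate F5. Its aryl lactone carbonyl should be reduced by NaBH4 (THF/H2O, −10 °C) far faster than an alkyl ester, to give 5.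

**Further compounds**

F1 | step 2 | (1R,2S,5R)-5-methyl-2-(2-phenylpropan-2-yl)cyclohexyl 3-bromo-2-oxopropanoate | CC(C)(c1ccccc1)[C@@H]2CC[C@@H](C)C[C@H]2OC(=O)C(=O)CBr
F2 | step 2 | (1R,2S,5R)-5-methyl-2-(2-phenylpropan-2-yl)cyclohexyl (2S)-3-bromo-2-hydroxy-2-(2-hydroxy-4-{[(3-methylbutanoyl)oxy]methyl}phenyl)propanoate | CC(C)(c1ccccc1)[C@@H]2CC[C@@H](C)C[C@H]2OC(=O)[C@](O)(CBr)c3ccc(COC(=O)CC(C)C)cc3O
F3 | step 6 | {4-[(2S)-1-acetoxy-3-bromo-2-hydroxypropan-2-yl]-3-[(triisopropylsilyl)oxy]phenyl}methyl 3-methylbutanoate | CC(=O)OC[C@](O)(CBr)c1ccc(COC(=O)CC(C)C)cc1O[Si](C(C)C)(C(C)C)C(C)C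
F4 | step 6 | [(2R)-2-(4-{[(3-methylbutanoyl)oxy]methyl}-2-[(triisopropylsilyl)oxy]phenyl)oxiran-2-yl]methyl acetate | CC(C)CC(=O)OCc1ccc(c(c1)O[Si](C(C)C)(C(C)C)C(C)C)[C@]2(COC(C)=O)CO2
F5 | step 3 | [(3S)-3-(bromomethyl)-3-hydroxy-2-oxo-2,3-dihydro-1-benzofuran-6-yl]methyl 3-methylbutanoate | O=C1Oc2cc(COC(=O)CC(C)C)ccc2[C@@]1(O)CBr
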